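The tetramer reads, top to bottom, epicatechin (unit 1), epigallocatechin gallate (unit 2), epicatechin (unit 3), catechin (unit 4), joined 4β→8. The route rests on opening the pyran ring (ring C) of unit 3 at O1–C8a and C3–C4. C3 sits between benzylic C4 and carbinol C2, so as a masked ketone it is an acyl-anion carbon; C8a, meta to the C5 and C7 oxygens, is an SNAr site of a 2,4,6-trifluorobenzyl group. One flask joins 1,3-dithiane, an aryl aldehyde and that bromide: benzylation at C3, then alkoxide closure at C8a. Dynamic kinetic reduction later sets C2 and C3; Friedel–Crafts couplings from C4 to C8 assemble the tetramer.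

Key step: step 1

Assumption: in step 4 one antipode of the TsDPEN catalyst is taken to reduce the (2R)-ketone to the (3R)-alcohol, by analogy with other alpha-aryl cyclic ketones; which one does so is to be established on the first run.

Step 1
Reactants: 1 1,3-dithiane; 2 3,4-bis(benzyloxy)benzaldehyde; 3 2,4,6-trifluorobenzyl bromide
Product: 8 racemic 2-[3,4-bis(benzyloxy)phenyl]-5,7-difluorospiro[chromane-3,2'-[1,3]dithiane], via 2-lithio-1,3-dithiane 4 (not isolated), via lithium alkoxide adduct 5 (not isolated), via C3-lithiated alkoxide 6 (not isolated), via C-benzylated lithium alkoxide 7 (not isolated)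
Conditions: 1, n-BuLi (1.0 equiv), THF, −30 °C; then 2, −78 °C; then n-BuLi (1.1 equiv), TMEDA, −78 to −20 °C; then 3, −78 °C; then DMPU, −78 to 50 °C
Reagents that add atoms: n-butyllithium, [Li]CCCC
Why: Corey–Seebach three-component linchpin coupling that ends in an intramolecular SNAr (a tandem SN2–SNAr annulation): lithiated dithiane 4 adds to aldehyde 2 (C2–C3), the second equivalent of n-BuLi removes the remaining dithiane proton of alkoxide 5, whose beta-oxido group is too poor a leaving group to eliminate, and the soft carbanion of 6 is benzylated by 3 at C3 (C3–C4). On warming in the presence of DMPU the lithium alkoxide O1 of 7 adds to C8a, the ortho C–F carbon that is meta to the other two fluorines, and fluoride leaves from the Meisenheimer adduct (O1–C8a). Ring C thus closes by a 6-exo addition–elimination, helped by the fully substituted C3. The closest known reactions are the one-pot double alkylation of 1,3-dithiane through an alkoxide-bearing 2-lithio-dithiane and the alkoxide SNAr closure of pyran rings onto 1,3,5-trifluoroarenes. The one new stereocentre, C2, is left uncontrolled on purpose, because it becomes epimerisable once C3 is unmasked as the ketone and is then set in step 4. The step needs C- before O-alkylation and a single ring size, which the far more nucleophilic carbanion, the single alkoxide of 7 and the two equivalent ortho fluorines should secure.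

Step 2
Reactants: 8 racemic 2-[3,4-bis(benzyloxy)phenyl]-5,7-difluorospiro[chromane-3,2'-[1,3]dithiane]
Product: 9 racemic 5,7-bis(benzyloxy)-2-[3,4-bis(benzyloxy)phenyl]spiro[chromane-3,2'-[1,3]dithiane]
Conditions: BnOH, NaH, NMP, 120 °C
Reagents that add atoms: benzyl alcohol, OCc1ccccc1
Why: Twofold nucleophilic aromatic substitution (SNAr) of the C5 and C7 fluorides by sodium benzyl oxide, each carbon being inductively activated by the meta heteroatoms of ring A, on a substrate with no enolisable site because C3 is still masked as the dithiane; no stereocentre is set.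

Step 3
Reactants: 9 racemic 5,7-bis(benzyloxy)-2-[3,4-bis(benzyloxy)phenyl]spiro[chromane-3,2'-[1,3]dithiane]
Product: 10 racemic 5,7-bis(benzyloxy)-2-[3,4-bis(benzyloxy)phenyl]chroman-3-one (tetra-O-benzylflavan-3-one)
Conditions: MeI, CaCO3, MeCN/H2O, 45 °C
Reagents that add atoms: water, O
Why: Alkylative dethioketalisation, in which S-methylation makes the dithiane a sulfonium leaving group, water hydrolyses the thionium ion and CaCO3 buffers the HI, under non-oxidising conditions that spare the benzyl ethers; C2 stays racemic, as the next step requires.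

Step 4
Reactants: 10 racemic 5,7-bis(benzyloxy)-2-[3,4-bis(benzyloxy)phenyl]chroman-3-one
Product: 11 (2R,3R)-5,7-bis(benzyloxy)-2-[3,4-bis(benzyloxy)phenyl]chroman-3-ol (5,7,3',4'-tetra-O-benzylepicatechin)
Conditions: RuCl(TsDPEN)(p-cymene) (2 mol %, antipode chosen for the 2R,3R configuration of 11), HCO2H/Et3N, DMF, 40 °C
Reagents that add atoms: none
Why: Noyori–Ikariya asymmetric transfer hydrogenation with dynamic kinetic resolution, in which Et3N interconverts the ketone enantiomers through the C2 enol (C2–H is alpha to the ketone, benzylic and O-substituted) while the chiral ruthenium hydride reduces the (2R)-ketone faster and adds hydride to C3 anti to the 2-aryl group, so the catalyst sets C2 as R and the substrate relays this to the cis (3R)-alcohol.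

Step 5
Reactants: 11 5,7,3',4'-tetra-O-benzylepicatechin
Product: 12 5,7,3',4'-tetra-O-benzyl-4β-(2-ethoxyethoxy)epicatechin (2R; 3-OH cis to the 2-aryl group; 4-alkoxy trans to the 3-OH)
Conditions: DDQ, 2-ethoxyethanol, CH2Cl2, rt
Reagents that add atoms: 2-ethoxyethanol, CCOCCO
Why: Oxidative benzylic etherification, in which DDQ removes hydride from C4, the benzylic position conjugated to the ortho and para oxygens of ring A, and 2-ethoxyethanol adds to the cation from the beta face, anti to the cis 2-aryl and 3-OH groups, which sets C4 as 3,4-trans.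

Step 6
Reactants: 13 (+)-catechin
Product: 14 (2R,3S)-5,7,3',4'-tetra-O-benzylcatechin
Conditions: BnBr, K2CO3, DMF, 0 °C to rt
Reagents that add atoms: benzyl bromide, BrCc1ccccc1
Why: Williamson ether synthesis under carbonate conditions, which benzylates the four phenols (pKa near 10) and leaves the secondary 3-OH free; no stereocentre is touched.

Step 7
Reactants: 12 5,7,3',4'-tetra-O-benzyl-4β-(2-ethoxyethoxy)epicatechin (unit 3); 14 5,7,3',4'-tetra-O-benzylcatechin (unit 4, in excess)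
Product: 15 5,7,3',4'-tetra-O-benzylepicatechin-(4β→8)-5,7,3',4'-tetra-O-benzylcatechin (units 3 and 4)
Conditions: TMSOTf (cat.), CH2Cl2, −78 °C
Reagents that add atoms: none
Why: Lewis-acid-promoted Friedel–Crafts-type interflavan coupling, in which TMSOTf ionises the C4 ether of 12 and C8 of 14, its most nucleophilic ring-A carbon, attacks the benzylic cation from the beta face, anti to the cis 2-aryl and 3-OH groups, which sets C4 of unit 3 as 4β (3,4-trans), while excess 14 suppresses further reaction of the product.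

Step 8
Reactants: 16 (−)-epigallocatechin
Product: 17 (2R,3R)-5,7-bis(benzyloxy)-2-[3,4,5-tris(benzyloxy)phenyl]chroman-3-ol (5,7,3',4',5'-penta-O-benzylepigallocatechin)
Conditions: BnBr, K2CO3, degassed DMF, Ar, 0 °C to rt
Reagents that add atoms: benzyl bromide, BrCc1ccccc1
Why: Williamson ether synthesis under carbonate conditions, which benzylates the five phenols and leaves the secondary 3-OH free for the acylation that follows; air is excluded because the pyrogallol ring is oxidation-prone, and no stereocentre is touched.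

Step 9
Reactants: 17 5,7,3',4',5'-penta-O-benzylepigallocatechin; 18 3,4,5-tris(benzyloxy)benzoic acid
Product: 19 (2R,3R)-5,7-bis(benzyloxy)-2-[3,4,5-tris(benzyloxy)phenyl]chroman-3-yl 3,4,5-tris(benzyloxy)benzoate (octa-O-benzyl epigallocatechin gallate)
Conditions: DCC, DMAP, CH2Cl2, rt
Reagents that add atoms: none
Why: Steglich esterification, in which the O-acylisourea of 18 is passed by DMAP as an acylpyridinium ion to the axial 3-OH, the only free hydroxyl of 17; the C–O bond at C3 is not broken, so the (2R,3R) configuration is retained.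

Step 10
Reactants: 19 octa-O-benzyl epigallocatechin gallate
Product: 20 4β-(2-ethoxyethoxy) derivative of 19 (4-alkoxy trans to the 3-O-galloyl group)
Conditions: DDQ, 2-ethoxyethanol, CH2Cl2, rt
Reagents that add atoms: 2-ethoxyethanol, CCOCCO
Why: The same DDQ-mediated oxidative benzylic etherification as in step 5, selective for C4 because only that C–H is conjugated to the ring-A oxygens, with the alcohol adding anti to the cis 2-aryl and 3-O-galloyl groups to set C4 as 4β.

Step 11
Reactants: 20 4β-(2-ethoxyethoxy) octa-O-benzyl epigallocatechin gallate (unit 2); 15 dimer of units 3 and 4 (in excess, recovered)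
Product: 21 octa-O-benzyl epigallocatechin gallate-(4β→8)-tetra-O-benzylepicatechin-(4β→8)-tetra-O-benzylcatechin (units 2 to 4)
Conditions: TMSOTf (cat.), CH2Cl2, −78 to −40 °C
Reagents that add atoms: none
Why: The same Friedel–Crafts-type coupling, in which the C4 cation of unit 2, shielded on its alpha face by the cis 2-aryl and 3-O-galloyl groups, is attacked from the beta face by C8 of unit 3, the only free C8 of 15 and its most reactive ring-A carbon, which sets C4 of unit 2 as 4β.

Step 12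
Reactants: 12 5,7,3',4'-tetra-O-benzyl-4β-(2-ethoxyethoxy)epicatechin (unit 1); 21 trimer of units 2 to 4
Product: 22 tetra-O-benzylepicatechin-(4β→8)-octa-O-benzyl epigallocatechin gallate-(4β→8)-tetra-O-benzylepicatechin-(4β→8)-tetra-O-benzylcatechin (fully benzylated tetramer)
Conditions: TMSOTf (cat.), CH2Cl2, −78 °C
Reagents that add atoms: none
Why: The same Friedel–Crafts-type coupling once more, in which the cation from 12 is attacked on its beta face by C8 of unit 2, the only free C8 position of 21, which sets C4 of unit 1 as 4β (3,4-trans).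

Step 13
Reactants: 22 fully benzylated tetramer
Product: 23 CNP0332815.1, epicatechin-(4β→8)-epigallocatechin 3-O-gallate-(4β→8)-epicatechin-(4β→8)-catechin
Conditions: H2 (1 atm), Pd(OH)2/C, THF/MeOH/H2O, rt
Reagents that add atoms: none
Why: Global hydrogenolysis of the twenty benzyl ethers under neutral conditions, which should leave the gallate ester, the interflavan bonds and all stereocentres untouched.

Compound list
1 | 1,3-dithiane | C1CSCSC1 | starting material
2 | 3,4-bis(benzyloxy)benzaldehyde | O=Cc1ccc(OCc2ccccc2)c(OCc2ccccc2)c1 | starting material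
3 | 2,4,6-trifluorobenzyl bromide | BrCc1c(F)cc(F)cc1F | starting material
4 | 2-lithio-1,3-dithiane | [Li]C1SCCCS1 | intermediate
5 | lithium alkoxide of racemic [3,4-bis(benzyloxy)phenyl](1,3-dithian-2-yl)methanol | [Li]OC(c1ccc(OCc2ccccc2)c(OCc2ccccc2)c1)C1SCCCS1 | intermediate
6 | C3-lithiated alkoxide (O,C-dilithio derivative of the same carbinol, racemic) | [Li]OC(c1ccc(OCc2ccccc2)c(OCc2ccccc2)c1)C1([Li])SCCCS1 | intermediate
7 | lithium alkoxide of racemic [3,4-bis(benzyloxy)phenyl][2-(2,4,6-trifluorobenzyl)-1,3-dithian-2-yl]methanol | [Li]OC(c1ccc(OCc2ccccc2)c(OCc2ccccc2)c1)C1(Cc2c(F)cc(F)cc2F)SCCCS1 | intermediate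
8 | racemic 2-[3,4-bis(benzyloxy)phenyl]-5,7-difluorospiro[chromane-3,2'-[1,3]dithiane] | Fc1cc(F)c2c(c1)OC(c1ccc(OCc3ccccc3)c(OCc3ccccc3)c1)C1(SCCCS1)C2 | intermediate
9 | racemic 5,7-bis(benzyloxy)-2-[3,4-bis(benzyloxy)phenyl]spiro[chromane-3,2'-[1,3]dithiane] | c1ccccc1COc1cc(OCc2ccccc2)c2c(c1)OC(c1ccc(OCc3ccccc3)c(OCc3ccccc3)c1)C1(SCCCS1)C2 | intermediate
10 | racemic 5,7-bis(benzyloxy)-2-[3,4-bis(benzyloxy)phenyl]chroman-3-one | O=C1Cc2c(OCc3ccccc3)cc(OCc3ccccc3)cc2OC1c1ccc(OCc3ccccc3)c(OCc3ccccc3)c1 | intermediate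
11 | (2R,3R)-5,7,3',4'-tetra-O-benzylepicatechin | O[C@@H]1Cc2c(OCc3ccccc3)cc(OCc3ccccc3)cc2O[C@@H]1c1ccc(OCc3ccccc3)c(OCc3ccccc3)c1 | intermediate
12 | 5,7,3',4'-tetra-O-benzyl-4β-(2-ethoxyethoxy)epicatechin | CCOCCO[C@H]1c2c(OCc5ccccc5)cc(OCc5ccccc5)cc2O[C@H](c2ccc(OCc5ccccc5)c(OCc5ccccc5)c2)[C@@H]1O | intermediate
13 | (+)-catechin, (2R,3S) | O[C@H]1Cc2c(O)cc(O)cc2O[C@@H]1c1ccc(O)c(O)c1 | starting material
14 | (2R,3S)-5,7,3',4'-tetra-O-benzylcatechin | O[C@H]1Cc2c(OCc3ccccc3)cc(OCc3ccccc3)cc2O[C@@H]1c1ccc(OCc3ccccc3)c(OCc3ccccc3)c1 | intermediate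
15 | tetra-O-benzylepicatechin-(4β→8)-tetra-O-benzylcatechin | c1c(OCc5ccccc5)cc(OCc5ccccc5)c2c1O[C@H](c1ccc(OCc5ccccc5)c(OCc5ccccc5)c1)[C@H](O)[C@H]2c1c(OCc5ccccc5)cc(OCc5ccccc5)c2c1O[C@H](c1ccc(OCc5ccccc5)c(OCc5ccccc5)c1)[C@@H](O)C2 | intermediate
16 | (−)-epigallocatechin, (2R,3R) | O[C@@H]1Cc2c(O)cc(O)cc2O[C@@H]1c1cc(O)c(O)c(O)c1 | starting material
17 | (2R,3R)-5,7,3',4',5'-penta-O-benzylepigallocatechin | O[C@@H]1Cc2c(OCc3ccccc3)cc(OCc3ccccc3)cc2O[C@@H]1c1cc(OCc3ccccc3)c(OCc3ccccc3)c(OCc3ccccc3)c1 | intermediate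
18 | 3,4,5-tris(benzyloxy)benzoic acid | OC(=O)c1cc(OCc2ccccc2)c(OCc2ccccc2)c(OCc2ccccc2)c1 | starting material
19 | octa-O-benzyl epigallocatechin gallate, (2R,3R) | O=C(O[C@@H]1Cc2c(OCc5ccccc5)cc(OCc5ccccc5)cc2O[C@@H]1c1cc(OCc5ccccc5)c(OCc5ccccc5)c(OCc5ccccc5)c1)c1cc(OCc5ccccc5)c(OCc5ccccc5)c(OCc5ccccc5)c1 | intermediate
20 | 4β-(2-ethoxyethoxy)-octa-O-benzyl epigallocatechin gallate | O=C(O[C@@H]1[C@@H](OCCOCC)c2c(OCc5ccccc5)cc(OCc5ccccc5)cc2O[C@@H]1c1cc(OCc5ccccc5)c(OCc5ccccc5)c(OCc5ccccc5)c1)c1cc(OCc5ccccc5)c(OCc5ccccc5)c(OCc5ccccc5)c1 | intermediate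
21 | benzylated trimer of units 2 to 4 | O=C(O[C@@H]1[C@@H](c2c(OCc5ccccc5)cc(OCc5ccccc5)c3c2O[C@H](c2ccc(OCc5ccccc5)c(OCc5ccccc5)c2)[C@H](O)[C@H]3c2c(OCc5ccccc5)cc(OCc5ccccc5)c3c2O[C@H](c2ccc(OCc5ccccc5)c(OCc5ccccc5)c2)[C@@H](O)C3)c2c(OCc5ccccc5)cc(OCc5ccccc5)cc2O[C@@H]1c1cc(OCc5ccccc5)c(OCc5ccccc5)c(OCc5ccccc5)c1)c1cc(OCc5ccccc5)c(OCc5ccccc5)c(OCc5ccccc5)c1 | intermediate
22 | fully benzylated tetramer (twenty benzyl ethers) | O=C(O[C@@H]1[C@@H](c2c(OCc5ccccc5)cc(OCc5ccccc5)c3c2O[C@H](c2ccc(OCc5ccccc5)c(OCc5ccccc5)c2)[C@H](O)[C@H]3c2c(OCc5ccccc5)cc(OCc5ccccc5)c3c2O[C@H](c2ccc(OCc5ccccc5)c(OCc5ccccc5)c2)[C@@H](O)C3)c2c(OCc5ccccc5)cc(OCc5ccccc5)c([C@H]3c4c(OCc5ccccc5)cc(OCc5ccccc5)cc4O[C@H](c4ccc(OCc5ccccc5)c(OCc5ccccc5)c4)[C@@H]3O)c2O[C@@H]1c1cc(OCc5ccccc5)c(OCc5ccccc5)c(OCc5ccccc5)c1)c1cc(OCc5ccccc5)c(OCc5ccccc5)c(OCc5ccccc5)c1 | intermediate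
23 | CNP0332815.1 | O=C(O[C@@H]1[C@@H](c2c(O)cc(O)c3c2O[C@H](c2ccc(O)c(O)c2)[C@H](O)[C@H]3c2c(O)cc(O)c3c2O[C@H](c2ccc(O)c(O)c2)[C@@H](O)C3)c2c(O)cc(O)c([C@H]3c4c(O)cc(O)cc4O[C@H](c4ccc(O)c(O)c4)[C@@H]3O)c2O[C@@H]1c1cc(O)c(O)c(O)c1)c1cc(O)c(O)c(O)c1 | target

Total step count: 13. Longest linear sequence: 9 steps (steps 1, 2, 3, 4, 5, 7, 11, 12, 13). Compound 12 serves twice, as unit 3 in step 7 and as unit 1 in step 12.

Steps most likely to fail

Step 1. The second lithiation, next to the lithium alkoxide, may be incomplete, or the alkoxide may revert to aldehyde and dithiane anion before the ring closes. The fallback runs from 2 to 8 stepwise and needs no dianion. Addition of 4 to 2 with aqueous work-up should give racemic [3,4-bis(benzyloxy)phenyl](1,3-dithian-2-yl)methanol F1. Parikh–Doering oxidation (SO3·pyridine, DMSO, Et3N), which spares the sulfides, should give 2-[3,4-bis(benzyloxy)benzoyl]-1,3-dithiane F2, whose C–H between the ketone and two sulfur atoms is acidic enough for NaH. C-benzylation with 3 (NaH, DMF) should give 2-[3,4-bis(benzyloxy)benzoyl]-2-(2,4,6-trifluorobenzyl)-1,3-dithiane F3. NaBH4 reduction should give racemic [3,4-bis(benzyloxy)phenyl][2-(2,4,6-trifluorobenzyl)-1,3-dithian-2-yl]methanol F4, and KOt-Bu in DMF should close ring C by SNAr to 8.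

Step 4. Racemisation at C2 may be slower than reduction, so that only a kinetic resolution results, or the facial preference of the catalyst may be low. The fallback runs from 10 to 11 by diastereoselective reduction and classical resolution. LiBH(s-Bu)3 in THF at −78 °C should add hydride anti to the 2-aryl group and give racemic cis-5,7,3',4'-tetra-O-benzylflavan-3-ol F5. Acetylation with Candida antarctica lipase B and vinyl acetate, which normally acylates the (R)-carbinol of this substitution pattern, should give (2R,3R)-3-O-acetyl-5,7,3',4'-tetra-O-benzylepicatechin F6. F6 is separated from the unreacted (2S,3S)-alcohol and cleaved with K2CO3 in MeOH to 11.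

Step 12. The electrophile may condense with itself through its own free C8, the trimer may be attacked at a C6 position, or the acid may cleave interflavan bonds already present. The fallback runs from 11 to 23 with a capped electrophile. NBS in CH2Cl2 at −78 °C should brominate 11 at C8 to 8-bromo-5,7,3',4'-tetra-O-benzylepicatechin F7. DDQ and 2-ethoxyethanol should give 8-bromo-5,7,3',4'-tetra-O-benzyl-4β-(2-ethoxyethoxy)epicatechin F8, which cannot act as a C8 nucleophile. TMSOTf coupling with 21 should give the 8-bromo benzylated tetramer F9 (22 with bromine at C8 of unit 1). Hydrogenolysis over Pd(OH)2/C with Et3N should remove the bromine together with the benzyl groups and give 23.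

Further compounds
F1 | step 1 | racemic [3,4-bis(benzyloxy)phenyl](1,3-dithian-2-yl)methanol | OC(c1ccc(OCc2ccccc2)c(OCc2ccccc2)c1)C1SCCCS1
F2 | step 1 | 2-[3,4-bis(benzyloxy)benzoyl]-1,3-dithiane | O=C(c1ccc(OCc2ccccc2)c(OCc2ccccc2)c1)C1SCCCS1
F3 | step 1 | 2-[3,4-bis(benzyloxy)benzoyl]-2-(2,4,6-trifluorobenzyl)-1,3-dithiane | O=C(c1ccc(OCc2ccccc2)c(OCc2ccccc2)c1)C1(Cc2c(F)cc(F)cc2F)SCCCS1
F4 | step 1 | racemic [3,4-bis(benzyloxy)phenyl][2-(2,4,6-trifluorobenzyl)-1,3-dithian-2-yl]methanol | OC(c1ccc(OCc2ccccc2)c(OCc2ccccc2)c1)C1(Cc2c(F)cc(F)cc2F)SCCCS1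
F5 | step 4 | racemic cis-5,7,3',4'-tetra-O-benzylflavan-3-ol (both enantiomers) | O[C@@H]1Cc2c(OCc3ccccc3)cc(OCc3ccccc3)cc2O[C@@H]1c1ccc(OCc3ccccc3)c(OCc3ccccc3)c1.O[C@H]1Cc2c(OCc3ccccc3)cc(OCc3ccccc3)cc2O[C@H]1c1ccc(OCc3ccccc3)c(OCc3ccccc3)c1
F6 | step 4 | (2R,3R)-3-O-acetyl-5,7,3',4'-tetra-O-benzylepicatechin | CC(=O)O[C@@H]1Cc2c(OCc3ccccc3)cc(OCc3ccccc3)cc2O[C@@H]1c1ccc(OCc3ccccc3)c(OCc3ccccc3)c1
F7 | step 12 | (2R,3R)-8-bromo-5,7,3',4'-tetra-O-benzylepicatechin | O[C@@H]1Cc2c(OCc3ccccc3)cc(OCc3ccccc3)c(Br)c2O[C@@H]1c1ccc(OCc3ccccc3)c(OCc3ccccc3)c1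
F8 | step 12 | 8-bromo-5,7,3',4'-tetra-O-benzyl-4β-(2-ethoxyethoxy)epicatechin | CCOCCO[C@H]1c2c(OCc5ccccc5)cc(OCc5ccccc5)c(Br)c2O[C@H](c2ccc(OCc5ccccc5)c(OCc5ccccc5)c2)[C@@H]1O
F9 | step 12 | 8-bromo benzylated tetramer (bromine at C8 of unit 1) | O=C(O[C@@H]1[C@@H](c2c(OCc5ccccc5)cc(OCc5ccccc5)c3c2O[C@H](c2ccc(OCc5ccccc5)c(OCc5ccccc5)c2)[C@H](O)[C@H]3c2c(OCc5ccccc5)cc(OCc5ccccc5)c3c2O[C@H](c2ccc(OCc5ccccc5)c(OCc5ccccc5)c2)[C@@H](O)C3)c2c(OCc5ccccc5)cc(OCc5ccccc5)c([C@H]3c4c(OCc5ccccc5)cc(OCc5ccccc5)c(Br)c4O[C@H](c4ccc(OCc5ccccc5)c(OCc5ccccc5)c4)[C@@H]3O)c2O[C@@H]1c1cc(OCc5ccccc5)c(OCc5ccccc5)c(OCc5ccccc5)c1)c1cc(OCc5ccccc5)c(OCc5ccccc5)c(OCc5ccccc5)c1
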